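(All runs were generated by integration for an exercise; scatter was added.)

A closed, stirred vessel holds J and E as a racemate together with the single-handed reagent Q.

| flask | J | E | Q | remark | time |
|---|---|---|---|---|---|
| spring | 2.5 × 10⁻⁴ M | 2.5 × 10⁻⁴ M | 1.1 equiv | run made earlier |  |
| noon | 3.8 × 10⁻⁴ M | 3.8 × 10⁻⁴ M | 1.1 equiv | run made earlier |  |
| winter | 5.0 × 10⁻⁴ M | 5.0 × 10⁻⁴ M | 1.7 equiv | run made earlier |  |
| flask | 5.0 × 10⁻⁴ M | 5.0 × 10⁻⁴ M | 1.10 equiv |  | 8.0 min |

| run | time / min | J / % | D / % |
|---|---|---|---|
| spring | 0.667 | 20.9 | 50.1 |
| spring | 1.33 | 22.1 | 51.7 |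
| spring | 2.00 | 22.0 | 52.0 |
| spring | 3.00 | 22.4 | 52.5 |
| spring | 4.00 | 22.6 | 52.3 |
| spring | 5.00 | 22.7 | 52.8 |
| noon | 0.250 | 18.1 | 42.9 |
| noon | 0.667 | 20.0 | 51.3 |
| noon | 1.33 | 22.5 | 53.1 |
| noon | 2.00 | 22.9 | 53.1 |
| noon | 3.00 | 22.7 | 52.6 |
| noon | 4.00 | 22.9 | 53.0 |
| noon | 5.00 | 22.3 | 52.6 |
| winter | 0.417 | 7.6 | 65.0 |
| winter | 1.33 | 6.9 | 78.3 |
| winter | 2.00 | 6.3 | 79.6 |
| winter | 3.00 | 7.6 | 79.3 |
| winter | 5.00 | 7.1 | 79.8 |

(scatter of a reading: 0.5 percentage points)

- Q is single-handed; J and E are mirror images of each other, charged as a racemate, each of them at the stated concentration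
- the earlier runs were read with a standard deviation of 0.5 percentage points
- the reaction counts as stopped when no species that holds the J and E together changes by six tenths of a point or more over the second half of the time
- the handed part of Q does not stay in what it makes, so the products of the two hands are mirror images too

- why nothing more happens at 8.0 min, or that something still does (all of J has reacted / Q has run out first / forward and back rates have come level / it is still moving)
- part of the J and E together gone at 8.0 min
- the D standing at 8.0 min, as a percentage of the J and E together charged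

Follow one molecule of Q. It meets J or E, takes one molecule with it and is spent, assuming one to one. Q is then the limiting reagent whenever its charge lies below J and E together. Equivalents count against J, and J and E together are twice J, so dividing the flask's equivalents by 2 gives 55.0%. This is the reagent ceiling, the charged Q as a share of the J and E together.

The readings test it. E is not read, so take [E] level with [J]. The last spring reading of J then gives 54.6% gone, against a ceiling of 55.0%. The last winter reading gives 85.8%, against 85.0%. The spring readings stand flat within the scatter from 2.00 min. The flask has 8.0 min, longer than that, and its [J] and [Q] are charged 2.00 times higher than in spring, which speeds a second-order step.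

The fork remains. D over the ceiling in the last spring reading gives a chance of 0.960 that a molecule of Q ends in D. This reckoning puts the flask at 55.0% gone and 52.8% D.

The forecast says Q has run out first, with 55% gone and 52.8% D: “The plateau is set by Q, not by time.”

In the flask, Q has run out first, with 55.0% gone and 52.6% D.

    Q + J → D (k = 580 /M/s)
    Q + E → L (k = 15.0 /M/s)
    J ⇌ E (k = 0.0350 /s)

At 8.00 min the flask keeps 0% of its charged Q, less than the 45% of its charged J. A neighbour flask with 0.440 equiv of Q has a ceiling of 22.0%, and the spring chance puts its D at 21.1%. That neighbour shows 22.0% gone and 21.3% D.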